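**Retrosynthetic overview** (flavanone numbering O1, C2, C3, C4, C4a, C5–C8, C8a; ring A = benzo ring, ring B = 2,4,6-trimethoxyphenyl, ring C = dihydropyranone)
1. Ring C of target 12 is opened at the C3–C4 bond and the C2–H is removed with it. This gives the achiral isomer 11, a salicylaldehyde whose O1 carries a 1-arylvinyl group. In the forward sense an enantioselective Rh-catalysed intramolecular hydroacylation closes ring C, creates the C4 ketone and sets C2, all in the last step.
2. Enabling feature: C3 is an unsubstituted CH2 between the C4 carbonyl and C2, and C2 bears only O1, ring B and H. Ring C therefore maps onto a formyl C–H plus a terminal 1,1-disubstituted enol ether held by O1, and the C5–OH of ring A hydrogen-bonds to the formyl oxygen and turns the C–H towards O1.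
3. 11 comes from 8 by a para-Claisen–Cope rearrangement. C8 is para to C5 in ring A, so a prenyl ether on O5 serves as protecting group and as source of the C8 prenyl group.
4. 8 comes from 7 by loss of HBr (C2=C3), and 7 comes from 4 and 6 by Mitsunobu etherification (O1–C2). Both 4 and 6 derive from aldehyde 1.
5. Ring order: rings A and B are bought as arenes. Ring C is the only ring formed, in step 7.

Key step: step 7

Assumption: the sense of induction of DTBM-SEGPHOS on this new substrate class cannot be derived with certainty, so the ligand is defined as the enantiomer that gives the (2S)-product in a small trial.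

Step 1
Reactants: 1 2,4,6-trimethoxybenzaldehyde
Product: 2 2,6-dihydroxy-4-methoxybenzaldehyde
Conditions: AlCl3 (4 equiv), CH2Cl2, 0 °C to reflux; then cold 1 M HCl
Reagents that add atoms: none
Why: Chelation-directed aryl methyl ether cleavage, in which AlCl3 bound to the formyl oxygen activates only the two ortho methoxy groups, as known for 2,6-dimethoxybenzaldehydes, while the para methoxy group stays.

Step 2
Reactants: 2 2,6-dihydroxy-4-methoxybenzaldehyde; 3 1-bromo-3-methylbut-2-ene (prenyl bromide)
Product: 4 2-hydroxy-4-methoxy-6-[(3-methylbut-2-en-1-yl)oxy]benzaldehyde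
Conditions: 3 (1.0 equiv), K2CO3 (1.1 equiv), acetone, rt to 45 °C
Reagents that add atoms: none
Why: Williamson ether synthesis on a symmetric diol, which should stop at the monoether because the remaining hydroxyl is locked in a hydrogen bond to the formyl group and is a much poorer nucleophile.

Step 3
Reactants: 1 2,4,6-trimethoxybenzaldehyde; 5 dibromomethane
Product: 6 2-bromo-1-(2,4,6-trimethoxyphenyl)ethan-1-ol (racemic)
Conditions: 5 (1.5 equiv), n-BuLi (1.4 equiv, slow addition to 1 + 5), THF, −78 °C; AcOH quench at −78 °C; used crude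
Reagents that add atoms: none
Why: Br/Li exchange gives bromomethyllithium in the presence of 1, this lithium carbenoid adds to the formyl group (carbenoid addition to a carbonyl compound), and the cold acidic quench stops the alkoxide before epoxide closure; the new stereocentre is racemic and is erased in step 5.

Step 4
Reactants: 4 2-hydroxy-4-methoxy-6-[(3-methylbut-2-en-1-yl)oxy]benzaldehyde; 6 2-bromo-1-(2,4,6-trimethoxyphenyl)ethan-1-ol
Product: 7 2-[2-bromo-1-(2,4,6-trimethoxyphenyl)ethoxy]-4-methoxy-6-[(3-methylbut-2-en-1-yl)oxy]benzaldehyde (racemic)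
Conditions: PPh3, DIAD, toluene, 0 °C to rt; Et3N-deactivated SiO2
Reagents that add atoms: none
Why: Mitsunobu etherification of an acidic ortho-formylphenol with a secondary benzylic alcohol under neutral conditions forms the O1–C2 bond, and the steric course is irrelevant because this centre becomes sp2 in step 5.

Step 5
Reactants: 7 2-[2-bromo-1-(2,4,6-trimethoxyphenyl)ethoxy]-4-methoxy-6-[(3-methylbut-2-en-1-yl)oxy]benzaldehyde
Product: 8 4-methoxy-2-[(3-methylbut-2-en-1-yl)oxy]-6-{[1-(2,4,6-trimethoxyphenyl)ethenyl]oxy}benzaldehyde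
Conditions: KOt-Bu (1.3 equiv), THF, −20 °C to rt; Et3N-deactivated SiO2
Reagents that add atoms: none
Why: E2 dehydrobromination of a beta-bromo ether, the classical route from 2-haloethyl aryl ethers to aryl vinyl ethers, removes the benzylic alpha-oxy hydrogen and the primary bromide, and the non-enolisable aldehyde and the prenyl ether tolerate the base.

Step 6
Reactants: 8 4-methoxy-2-[(3-methylbut-2-en-1-yl)oxy]-6-{[1-(2,4,6-trimethoxyphenyl)ethenyl]oxy}benzaldehyde
Product: 11 6-hydroxy-4-methoxy-3-(3-methylbut-2-en-1-yl)-2-{[1-(2,4,6-trimethoxyphenyl)ethenyl]oxy}benzaldehyde, via ortho-dienone 9 (not isolated), via para-dienone 10 (not isolated)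
Conditions: Eu(fod)3 (10 mol %), NaHCO3 (solid buffer), PhCl, 85 °C
Reagents that add atoms: none
Why: Aromatic Claisen rearrangement to the free ortho carbon followed by Cope rearrangement to the para carbon and tautomerisation (para-Claisen–Cope), a sequence known under catalysis by this complex of trivalent europium for prenyl ethers ortho to a carbonyl group such as 5-O-prenylflavonoids, and this mild Lewis acid is known to leave enol ethers intact.

Step 7
Reactants: 11 6-hydroxy-4-methoxy-3-(3-methylbut-2-en-1-yl)-2-{[1-(2,4,6-trimethoxyphenyl)ethenyl]oxy}benzaldehyde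
Product: 12 (2S)-5-hydroxy-7-methoxy-8-(3-methylbut-2-en-1-yl)-2-(2,4,6-trimethoxyphenyl)-2,3-dihydro-4H-chromen-4-one
Conditions: [Rh(cod)Cl]2 (5 mol %), DTBM-SEGPHOS (10 mol %, the enantiomer that delivers (2S)-12), NaB[3,5-(CF3)2C6H3]4 (10 mol %), 4 Å MS, dry THF, 60 °C
Reagents that add atoms: none
Why: Proposed new method: the cationic complex of monovalent rhodium binds the enol-ether alkene of 11, adds oxidatively into the formyl C–H bond to give an acyl hydride of trivalent rhodium, the C2=C3 bond inserts into Rh–H with hydrogen going to C2 and rhodium to the unsubstituted C3, and C–C reductive elimination from the seven-membered acyl alkyl rhodacycle forms the C3–C4 bond and frees the catalyst. The closest known reaction type is the rhodium/bisphosphine-catalysed enantioselective endo-hydroacylation of ortho-allylbenzaldehydes that carry a 1,1-disubstituted alkene, which gives 3-substituted 3,4-dihydronaphthalen-1(2H)-ones; 11 is the analogue with O1 in place of the benzylic CH2, and an aryl enol ether has not been shown as the alkene partner. Ring C closes in a formal 6-endo-trig mode, both alkene carbons ending up in the ring. C2, the only stereocentre, is set under catalyst control when the chiral bisphosphine pocket lets only one face of the prochiral alkene meet the hydride. The step needs regioselectivity against 5-exo closure to a 2-aryl-2-methylbenzofuran-3-one, secured because that path would require a tertiary alkyl–rhodium bond at C2 between O1 and the two ortho-methoxy groups of ring B, and chemoselectivity against the prenyl alkene, secured because that alkene is trisubstituted and sits meta to the formyl carbon out of reach of the acyl hydride. The hydrogen bond from the C5–OH to the formyl oxygen keeps the C–H bond turned towards O1, C2 has no allylic hydrogen so no alkene migration can compete, and the neutral conditions of this last step should leave the base- and acid-labile C2 configuration untouched.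

**Compound list**
1 | 2,4,6-trimethoxybenzaldehyde | COc1cc(OC)c(C=O)c(OC)c1 | starting material
2 | 2,6-dihydroxy-4-methoxybenzaldehyde | O=Cc1c(O)cc(OC)cc1O | intermediate
3 | 1-bromo-3-methylbut-2-ene | CC(C)=CCBr | starting material
4 | 2-hydroxy-4-methoxy-6-[(3-methylbut-2-en-1-yl)oxy]benzaldehyde | O=Cc1c(O)cc(OC)cc1OCC=C(C)C | intermediate
5 | dibromomethane | BrCBr | starting material
6 | 2-bromo-1-(2,4,6-trimethoxyphenyl)ethan-1-ol (racemic) | COc1cc(OC)c(C(O)CBr)c(OC)c1 | intermediate
7 | 2-[2-bromo-1-(2,4,6-trimethoxyphenyl)ethoxy]-4-methoxy-6-[(3-methylbut-2-en-1-yl)oxy]benzaldehyde (racemic) | O=Cc1c(OC(CBr)c2c(OC)cc(OC)cc2OC)cc(OC)cc1OCC=C(C)C | intermediate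
8 | 4-methoxy-2-[(3-methylbut-2-en-1-yl)oxy]-6-{[1-(2,4,6-trimethoxyphenyl)ethenyl]oxy}benzaldehyde | O=Cc1c(OC(=C)c2c(OC)cc(OC)cc2OC)cc(OC)cc1OCC=C(C)C | intermediate
9 | 4-methoxy-5-(2-methylbut-3-en-2-yl)-6-oxo-2-{[1-(2,4,6-trimethoxyphenyl)ethenyl]oxy}cyclohexa-1,3-diene-1-carbaldehyde (racemic, not isolated) | O=CC1=C(OC(=C)c2c(OC)cc(OC)cc2OC)C=C(OC)C(C(C)(C)C=C)C1=O | intermediate
10 | 4-methoxy-3-(3-methylbut-2-en-1-yl)-6-oxo-2-{[1-(2,4,6-trimethoxyphenyl)ethenyl]oxy}cyclohexa-1,4-diene-1-carbaldehyde (racemic, not isolated) | O=CC1=C(OC(=C)c2c(OC)cc(OC)cc2OC)C(CC=C(C)C)C(OC)=CC1=O | intermediate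
11 | 6-hydroxy-4-methoxy-3-(3-methylbut-2-en-1-yl)-2-{[1-(2,4,6-trimethoxyphenyl)ethenyl]oxy}benzaldehyde | O=Cc1c(O)cc(OC)c(CC=C(C)C)c1OC(=C)c1c(OC)cc(OC)cc1OC | intermediate
12 | (2S)-5-hydroxy-7-methoxy-8-(3-methylbut-2-en-1-yl)-2-(2,4,6-trimethoxyphenyl)-2,3-dihydro-4H-chromen-4-one | COc1cc(OC)c([C@@H]2CC(=O)c3c(O)cc(OC)c(CC=C(C)C)c3O2)c(OC)c1 | target

Total step count: 7. Longest linear sequence: 6 (steps 1, 2, 4, 5, 6, 7).

**Steps most likely to fail**

Step 7.
- What may go wrong: decarbonylation of the doubly ortho-substituted acyl hydride; binding of the cationic rhodium by the electron-rich arenes; acid-type aldol closure of the enol ether onto the formyl group followed by loss of water; or poor facial selectivity at the crowded alkene.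
- Fallback (known chemistry, same ring-closing bond): it sets out from 7 and comes back at 12.
- The formyl group of 7 is converted into its enaminol acyl-anion equivalent by an N-heterocyclic carbene (3-benzyl-5-(2-hydroxyethyl)-4-methylthiazolium chloride, Cs2CO3, THF). This displaces the primary bromide in an intramolecular nucleophilic substitution, a reaction type known to give chroman-4-ones from 2-(2-haloethoxy)benzaldehydes. It should give racemic 7-methoxy-5-(prenyloxy)-2-(2,4,6-trimethoxyphenyl)chroman-4-one F1.
- Eu(fod)3-catalysed para-Claisen–Cope rearrangement, known for 5-O-prenylflavanones, should move the prenyl group to C8 and give the racemic 8-prenylflavanone F2.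
- Kinetic resolution by asymmetric transfer hydrogenation, known for racemic flavanones, uses RuCl[(R,R)-TsDPEN](p-cymene) or its mirror image in HCO2H/Et3N. It should reduce the (2R)-ketone to the (2R,4R)-flavan-4-ol F3 and leave 12, which is separated by chromatography.

Step 5.
- What may go wrong: the base removes a hydrogen next to bromine and the stabilised aryloxide is expelled from the strongly cation-stabilising benzylic carbon, so the ether is cleaved instead of HBr being lost.
- Fallback: it sets out from 7 and comes back at 8, and it replaces the base-induced elimination by a syn-elimination that can reach only the C2 hydrogen.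
- The bromide of 7 is displaced with benzeneselenol and Cs2CO3 in DMF at 0 °C to give the beta-(phenylselanyl) ether F4.
- One equivalent of mCPBA at −78 °C gives the selenoxide F5.
- Warming with i-Pr2NEt should release 8.

Step 4.
- What may go wrong: ionisation of the activated alcohol, followed by proton loss, capture by the hydrazide or C-alkylation of ring A instead of O-alkylation.
- Fallback: it sets out from 4 and comes back at 8, bypassing 6 and 7. The enol ether is built by carbonyl methylenation.
- Acylation of 4 with 2,4,6-trimethoxybenzoyl chloride (Et3N, DMAP, CH2Cl2) should give the aryl 2,4,6-trimethoxybenzoate F6.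
- NaBH4 (THF/MeOH, −20 °C) reduces the formyl group to the benzylic alcohol F7.
- TBSCl and imidazole give the silyl ether F8.
- Petasis methylenation (Cp2TiMe2, toluene, 70 °C) turns the ester into the silylated enol ether F9.
- Bu4NF frees the enol ether alcohol F10.
- MnO2 in CH2Cl2 oxidises it to 8.

**Further compounds**
F1 | step 7 | racemic 7-methoxy-5-[(3-methylbut-2-en-1-yl)oxy]-2-(2,4,6-trimethoxyphenyl)chroman-4-one | COc1cc(OC)c(C2CC(=O)c3c(OCC=C(C)C)cc(OC)cc3O2)c(OC)c1
F2 | step 7 | racemic 5-hydroxy-7-methoxy-8-(3-methylbut-2-en-1-yl)-2-(2,4,6-trimethoxyphenyl)chroman-4-one | COc1cc(OC)c(C2CC(=O)c3c(O)cc(OC)c(CC=C(C)C)c3O2)c(OC)c1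
F3 | step 7 | (2R,4R)-7-methoxy-8-(3-methylbut-2-en-1-yl)-2-(2,4,6-trimethoxyphenyl)chromane-4,5-diol | COc1cc(OC)c([C@H]2C[C@@H](O)c3c(O)cc(OC)c(CC=C(C)C)c3O2)c(OC)c1
F4 | step 5 | 4-methoxy-2-[(3-methylbut-2-en-1-yl)oxy]-6-[2-(phenylselanyl)-1-(2,4,6-trimethoxyphenyl)ethoxy]benzaldehyde (racemic) | O=Cc1c(OC(C[Se]c2ccccc2)c2c(OC)cc(OC)cc2OC)cc(OC)cc1OCC=C(C)C
F5 | step 5 | selenoxide of F4 | O=Cc1c(OC(C[Se](=O)c2ccccc2)c2c(OC)cc(OC)cc2OC)cc(OC)cc1OCC=C(C)C
F6 | step 4 | 2-formyl-5-methoxy-3-[(3-methylbut-2-en-1-yl)oxy]phenyl 2,4,6-trimethoxybenzoate | O=Cc1c(OC(=O)c2c(OC)cc(OC)cc2OC)cc(OC)cc1OCC=C(C)C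
F7 | step 4 | 2-(hydroxymethyl)-5-methoxy-3-[(3-methylbut-2-en-1-yl)oxy]phenyl 2,4,6-trimethoxybenzoate | OCc1c(OC(=O)c2c(OC)cc(OC)cc2OC)cc(OC)cc1OCC=C(C)C
F8 | step 4 | tert-butyldimethylsilyl ether of F7 | CC(C)(C)[Si](C)(C)OCc1c(OC(=O)c2c(OC)cc(OC)cc2OC)cc(OC)cc1OCC=C(C)C
F9 | step 4 | tert-butyldimethylsilyl ether of F10 | CC(C)(C)[Si](C)(C)OCc1c(OC(=C)c2c(OC)cc(OC)cc2OC)cc(OC)cc1OCC=C(C)C
F10 | step 4 | (4-methoxy-2-[(3-methylbut-2-en-1-yl)oxy]-6-{[1-(2,4,6-trimethoxyphenyl)ethenyl]oxy}phenyl)methanol | OCc1c(OC(=C)c2c(OC)cc(OC)cc2OC)cc(OC)cc1OCC=C(C)C
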